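**Retrosynthetic overview**

- The strategy rests on the furan C2=C3 bond. C2 (bound to O1 and ring B) is at the carboxyl oxidation level and C3 (bound to C3a, carrying the one-carbon substituent) is a ketone carbon, so the bond is cut to a ring A acetyl group on C3a and a ring B aroyl ester on the C7a oxygen.
- Forward, that bond is made by a low-valent titanium keto-ester coupling of 12 to the 3-methylbenzofuran 13. The furan is the only ring formed; rings A and B are bought as benzenoid starting materials.
- 12 comes from the symmetric acetophenone 4: O-(1,1-dimethylallyl)ation of one hydroxyl, aroylation of the other with acid chloride 8, aromatic Claisen shift of the allyl group to the future C5, silylation of the freed C4 hydroxyl.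
- After ring closure: Markovnikov hydration of the prenyl group, DDQ oxidation of the C3 methyl to the aldehyde, one fluoride step for all three silyl ethers.

Key step: step 8

Remark: the target has no stereocentre. All three phenols are carried as tert-butyldimethylsilyl (TBS) ethers so that a single fluoride treatment ends the route and the C3 aldehyde never meets hydrogenation conditions.

**Route**

Step 1
Reactants: 1 2-methylbut-3-en-2-ol
Product: 3 tert-butyl 2-methylbut-3-en-2-yl carbonate, via lithium 2-methylbut-3-en-2-olate 2 (not isolated)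
Conditions: n-BuLi, THF, 0 °C; then Boc2O, 0 °C to rt; water quench
Reagents that add atoms: di-tert-butyl dicarbonate, CC(C)(C)OC(=O)OC(=O)OC(C)(C)C
Why: Alkoxide acylation, in which the lithium alkoxide of the tertiary allylic alcohol attacks Boc2O and expels tert-butyl carbonate (which loses CO2) to give the mixed carbonate.

Step 2
Reactants: 4 2',6'-dihydroxy-4'-methoxyacetophenone; 3 tert-butyl 2-methylbut-3-en-2-yl carbonate
Product: 5 1-[2-hydroxy-4-methoxy-6-(2-methylbut-3-en-2-yloxy)phenyl]ethanone
Conditions: Pd(PPh3)4 (cat.), THF, 0 °C to rt, short reaction time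
Reagents that add atoms: none
Why: Tsuji–Trost O-allylation, in which zerovalent palladium ionises 3 to a 1,1-dimethyl-π-allyl complex with loss of CO2 and the non-chelated phenol of symmetric 4 attacks the more substituted allyl terminus, while the second hydroxyl stays locked in a hydrogen bond to the acetyl group and is left free.

Step 3
Reactants: 6 2,4-dihydroxybenzoic acid
Product: 7 tert-butyldimethylsilyl 2,4-bis(tert-butyldimethylsilyloxy)benzoate
Conditions: TBSCl (excess), imidazole, DMF, rt
Reagents that add atoms: tert-butyldimethylsilyl chloride, CC(C)(C)[Si](C)(C)Cl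
Why: Imidazole-promoted silylation caps both phenols and the carboxyl group in one operation.

Step 4
Reactants: 7 tert-butyldimethylsilyl 2,4-bis(tert-butyldimethylsilyloxy)benzoate
Product: 8 2,4-bis(tert-butyldimethylsilyloxy)benzoyl chloride
Conditions: (COCl)2, DMF (cat.), CH2Cl2, 0 °C to rt; volatiles including TBSCl removed under high vacuum, used crude
Reagents that add atoms: oxalyl chloride, O=C(Cl)C(=O)Cl
Why: The Vilsmeier chloroiminium salt converts a silyl ester directly into the acid chloride under neutral conditions, so no HCl is released and the aryl silyl ethers survive.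

Step 5
Reactants: 5 1-[2-hydroxy-4-methoxy-6-(2-methylbut-3-en-2-yloxy)phenyl]ethanone; 8 2,4-bis(tert-butyldimethylsilyloxy)benzoyl chloride
Product: 9 2-acetyl-5-methoxy-3-(2-methylbut-3-en-2-yloxy)phenyl 2,4-bis(tert-butyldimethylsilyloxy)benzoate
Conditions: Et3N, DMAP (cat.), CH2Cl2, 0 °C to rt
Reagents that add atoms: none
Why: DMAP-catalysed O-acylation of the only free (chelated) phenol by the acid chloride, under base too mild for a Baker–Venkataraman acyl shift or for ionisation of the tertiary allyl ether.

Step 6
Reactants: 9 2-acetyl-5-methoxy-3-(2-methylbut-3-en-2-yloxy)phenyl 2,4-bis(tert-butyldimethylsilyloxy)benzoate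
Product: 11 2-acetyl-3-hydroxy-5-methoxy-4-(3-methylbut-2-enyl)phenyl 2,4-bis(tert-butyldimethylsilyloxy)benzoate, via ortho-dienone 10 (not isolated)
Conditions: o-xylene, 140 °C
Reagents that add atoms: none
Why: Aromatic Claisen rearrangement, in which the [3,3] shift goes to the only unsubstituted ortho carbon (the other carries the acetyl group), inverts the 1,1-dimethylallyl unit into a prenyl group, and is made irreversible by tautomerisation of dienone 10 to the phenol.

Step 7
Reactants: 11 2-acetyl-3-hydroxy-5-methoxy-4-(3-methylbut-2-enyl)phenyl 2,4-bis(tert-butyldimethylsilyloxy)benzoate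
Product: 12 2-acetyl-3-(tert-butyldimethylsilyloxy)-5-methoxy-4-(3-methylbut-2-enyl)phenyl 2,4-bis(tert-butyldimethylsilyloxy)benzoate
Conditions: TBSOTf, 2,6-lutidine, CH2Cl2, 0 °C
Reagents that add atoms: tert-butyldimethylsilyl triflate, CC(C)(C)[Si](C)(C)OS(=O)(=O)C(F)(F)F
Why: Silyl triflate silylation is strong enough for the chelated, doubly flanked phenol, and the non-nucleophilic base leaves the aryl ester and the alkene untouched.

Step 8
Reactants: 12 2-acetyl-3-(tert-butyldimethylsilyloxy)-5-methoxy-4-(3-methylbut-2-enyl)phenyl 2,4-bis(tert-butyldimethylsilyloxy)benzoate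
Product: 13 2-[2,4-bis(tert-butyldimethylsilyloxy)phenyl]-4-(tert-butyldimethylsilyloxy)-6-methoxy-3-methyl-5-(3-methylbut-2-enyl)benzofuran
Conditions: TiCl3, Zn dust, DME, reflux (slurry pre-reduced), slow addition of 12 by syringe pump; filtration through silica
Reagents that add atoms: none
Why: Low-valent titanium from TiCl3 and Zn transfers electrons to the acetyl carbonyl of 12 to give a titanium-bound ketyl, whose carbon attacks the ester carbonyl held on the ortho oxygen; the titanium 2,3-diolate so formed is deoxygenated on the oxophilic metal to the C2=C3 double bond, with aromatisation of the furan as driving force. The closest known reaction is the titanium-induced oxo-ester (McMurry-type) cyclisation of ortho-acyloxy aryl ketones to 2,3-disubstituted benzofurans. The furan ring closes in a 5-exo-trig mode, the ketyl carbon (future C3) adding to the trigonal ester carbon (future C2) whose C=O lies outside the new ring. No stereocentre is formed. The step needs the intramolecular keto-ester coupling to win over intermolecular pinacol or olefin coupling of two ketones and over simple ketone reduction; the two ortho oxygen substituents flanking the ketone block dimerisation, the ester carbonyl sits within five-ring reach, and slow addition keeps the substrate dilute. The aryl silyl ethers, the methyl ether and the isolated trisubstituted alkene are not reduced by the reagent.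

Step 9
Reactants: 13 2-[2,4-bis(tert-butyldimethylsilyloxy)phenyl]-4-(tert-butyldimethylsilyloxy)-6-methoxy-3-methyl-5-(3-methylbut-2-enyl)benzofuran
Product: 14 4-{2-[2,4-bis(tert-butyldimethylsilyloxy)phenyl]-4-(tert-butyldimethylsilyloxy)-6-methoxy-3-methylbenzofuran-5-yl}-2-methylbutan-2-ol
Conditions: Co(acac)2 (cat.), PhSiH3, O2 (1 atm), THF, rt
Reagents that add atoms: dioxygen, O=O
Why: Mukaiyama hydration, in which a cobalt hydride transfers a hydrogen atom to the trisubstituted alkene, the tertiary radical is trapped by O2 and the peroxide is reduced by the silane, giving the Markovnikov tertiary alcohol while the aromatic furan and the silyl ethers stay inert.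

Step 10
Reactants: 14 4-{2-[2,4-bis(tert-butyldimethylsilyloxy)phenyl]-4-(tert-butyldimethylsilyloxy)-6-methoxy-3-methylbenzofuran-5-yl}-2-methylbutan-2-ol
Product: 16 2-[2,4-bis(tert-butyldimethylsilyloxy)phenyl]-4-(tert-butyldimethylsilyloxy)-5-(3-hydroxy-3-methylbutyl)-6-methoxybenzofuran-3-carbaldehyde, via hydroxymethyl compound 15 (not isolated)
Conditions: DDQ (about 2.5 equiv), 1,4-dioxane/H2O, rt
Reagents that add atoms: water, O
Why: DDQ benzylic oxidation, in which hydride loss from the C3 methyl gives a cation stabilised by O1 and ring B through C2, water traps it to alcohol 15 and a second hydride abstraction gives the aldehyde, which is deactivated towards further oxidation; the C5 benzylic CH2 is held out of alignment with the ring by its two ortho substituents and should not compete.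

Step 11
Reactants: 16 2-[2,4-bis(tert-butyldimethylsilyloxy)phenyl]-4-(tert-butyldimethylsilyloxy)-5-(3-hydroxy-3-methylbutyl)-6-methoxybenzofuran-3-carbaldehyde
Product: 17 2-(2,4-dihydroxyphenyl)-4-hydroxy-5-(3-hydroxy-3-methylbutyl)-6-methoxybenzofuran-3-carbaldehyde (ebenfuran V)
Conditions: TBAF, AcOH, THF, 0 °C
Reagents that add atoms: none
Why: Fluoride-driven cleavage of the three aryl silyl ethers (strong Si–F bond), buffered with acetic acid so that the phenoxides are protonated at once and the tertiary alcohol and the aldehyde are not exposed to acid or strong base.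

**Compound list**

1 | 2-methylbut-3-en-2-ol | C=CC(C)(C)O | starting material
2 | lithium 2-methylbut-3-en-2-olate | [Li+].[O-]C(C)(C)C=C | intermediate
3 | tert-butyl 2-methylbut-3-en-2-yl carbonate | C=CC(C)(C)OC(=O)OC(C)(C)C | intermediate
4 | 2',6'-dihydroxy-4'-methoxyacetophenone | CC(=O)c1c(O)cc(OC)cc1O | starting material
5 | 1-[2-hydroxy-4-methoxy-6-(2-methylbut-3-en-2-yloxy)phenyl]ethanone | CC(=O)c1c(O)cc(OC)cc1OC(C)(C)C=C | intermediate
6 | 2,4-dihydroxybenzoic acid | O=C(O)c1ccc(O)cc1O | starting material
7 | tert-butyldimethylsilyl 2,4-bis(tert-butyldimethylsilyloxy)benzoate | CC(C)(C)[Si](C)(C)OC(=O)c1ccc(O[Si](C)(C)C(C)(C)C)cc1O[Si](C)(C)C(C)(C)C | intermediate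
8 | 2,4-bis(tert-butyldimethylsilyloxy)benzoyl chloride | O=C(Cl)c1ccc(O[Si](C)(C)C(C)(C)C)cc1O[Si](C)(C)C(C)(C)C | intermediate
9 | 2-acetyl-5-methoxy-3-(2-methylbut-3-en-2-yloxy)phenyl 2,4-bis(tert-butyldimethylsilyloxy)benzoate | CC(=O)c1c(OC(=O)c2ccc(O[Si](C)(C)C(C)(C)C)cc2O[Si](C)(C)C(C)(C)C)cc(OC)cc1OC(C)(C)C=C | intermediate
10 | 2-acetyl-5-methoxy-4-(3-methylbut-2-enyl)-3-oxocyclohexa-1,5-dienyl 2,4-bis(tert-butyldimethylsilyloxy)benzoate (ortho-dienone, racemic) | CC(=O)C1=C(OC(=O)c2ccc(O[Si](C)(C)C(C)(C)C)cc2O[Si](C)(C)C(C)(C)C)C=C(OC)C(CC=C(C)C)C1=O | intermediate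
11 | 2-acetyl-3-hydroxy-5-methoxy-4-(3-methylbut-2-enyl)phenyl 2,4-bis(tert-butyldimethylsilyloxy)benzoate | CC(=O)c1c(OC(=O)c2ccc(O[Si](C)(C)C(C)(C)C)cc2O[Si](C)(C)C(C)(C)C)cc(OC)c(CC=C(C)C)c1O | intermediate
12 | 2-acetyl-3-(tert-butyldimethylsilyloxy)-5-methoxy-4-(3-methylbut-2-enyl)phenyl 2,4-bis(tert-butyldimethylsilyloxy)benzoate | CC(=O)c1c(OC(=O)c2ccc(O[Si](C)(C)C(C)(C)C)cc2O[Si](C)(C)C(C)(C)C)cc(OC)c(CC=C(C)C)c1O[Si](C)(C)C(C)(C)C | intermediate
13 | 2-[2,4-bis(tert-butyldimethylsilyloxy)phenyl]-4-(tert-butyldimethylsilyloxy)-6-methoxy-3-methyl-5-(3-methylbut-2-enyl)benzofuran | Cc1c(-c2ccc(O[Si](C)(C)C(C)(C)C)cc2O[Si](C)(C)C(C)(C)C)oc2cc(OC)c(CC=C(C)C)c(O[Si](C)(C)C(C)(C)C)c12 | intermediate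
14 | 4-{2-[2,4-bis(tert-butyldimethylsilyloxy)phenyl]-4-(tert-butyldimethylsilyloxy)-6-methoxy-3-methylbenzofuran-5-yl}-2-methylbutan-2-ol | Cc1c(-c2ccc(O[Si](C)(C)C(C)(C)C)cc2O[Si](C)(C)C(C)(C)C)oc2cc(OC)c(CCC(C)(C)O)c(O[Si](C)(C)C(C)(C)C)c12 | intermediate
15 | {2-[2,4-bis(tert-butyldimethylsilyloxy)phenyl]-4-(tert-butyldimethylsilyloxy)-5-(3-hydroxy-3-methylbutyl)-6-methoxybenzofuran-3-yl}methanol | OCc1c(-c2ccc(O[Si](C)(C)C(C)(C)C)cc2O[Si](C)(C)C(C)(C)C)oc2cc(OC)c(CCC(C)(C)O)c(O[Si](C)(C)C(C)(C)C)c12 | intermediate
16 | 2-[2,4-bis(tert-butyldimethylsilyloxy)phenyl]-4-(tert-butyldimethylsilyloxy)-5-(3-hydroxy-3-methylbutyl)-6-methoxybenzofuran-3-carbaldehyde | O=Cc1c(-c2ccc(O[Si](C)(C)C(C)(C)C)cc2O[Si](C)(C)C(C)(C)C)oc2cc(OC)c(CCC(C)(C)O)c(O[Si](C)(C)C(C)(C)C)c12 | intermediate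
17 | 2-(2,4-dihydroxyphenyl)-4-hydroxy-5-(3-hydroxy-3-methylbutyl)-6-methoxybenzofuran-3-carbaldehyde (ebenfuran V) | COc1cc2oc(-c3ccc(O)cc3O)c(C=O)c2c(O)c1CCC(C)(C)O | target

**Step count**

Total: 11 steps. Longest linear sequence: 9 steps (6 to 17 through steps 3 to 11).

**Steps most likely to fail**

Step 8 (key step). The ketone may be reduced or pinacol-coupled between two molecules instead of closing onto the ester, the aryl ester may be cleaved reductively, or the silyl ethers may be lost to the Lewis-acidic titanium and zinc chlorides. The fallback forms the same C2=C3 bond by an intramolecular Wittig reaction and sets out from 12. i-Bu2AlH (excess) in CH2Cl2 at −78 °C should reduce the ketone and cleave the aryl ester to give 3-(tert-butyldimethylsilyloxy)-2-(1-hydroxyethyl)-5-methoxy-4-(3-methylbut-2-enyl)phenol F1 (racemic). PPh3·HBr in refluxing MeCN should convert the ortho-hydroxybenzylic alcohol into {1-[2-(tert-butyldimethylsilyloxy)-6-hydroxy-4-methoxy-3-(3-methylbut-2-enyl)phenyl]ethyl}triphenylphosphonium bromide F2 (racemic). Treatment of F2 with acid chloride 8 and Et3N in refluxing toluene should acylate the phenol, form the ylide and close the furan onto the ester carbonyl with loss of triphenylphosphine oxide, coming back to the route at 13.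

Step 10. Hydride abstraction may occur at the C5 benzylic methylene, the electron-rich rings may be degraded by the quinone, or the oxidation may stall at alcohol 15. The fallback sets out from 14 and replaces the hydride-abstracting quinone by an ene-type allylic oxidation of the methyl group on the enol-ether-like C2=C3 bond (Riley oxidation, SeO2 in refluxing 1,4-dioxane), with MnO2 in CH2Cl2 to finish any 15 that remains; it comes back at 16 and makes no compound outside the list.

Step 2. The phenol may attack the less substituted allyl terminus (or the tertiary ether may isomerise on palladium to the linear prenyl ether), the phloroglucinol-type ring may be C-allylated, or both hydroxyls may be alkylated. The fallback sets out from 4 and builds the tertiary ether by copper-catalysed propargylation followed by semi-hydrogenation. 3-Chloro-3-methylbut-1-yne with DBU and CuCl2 (cat.) in MeCN at 0 °C should give 1-[2-hydroxy-4-methoxy-6-(2-methylbut-3-yn-2-yloxy)phenyl]ethanone F3. H2 (1 atm) over Pd/CaCO3 poisoned with Pb(OAc)2, with quinoline in EtOAc, should reduce the alkyne to the alkene, coming back at 5.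

**Further compounds**

F1 | step 8 | 3-(tert-butyldimethylsilyloxy)-2-(1-hydroxyethyl)-5-methoxy-4-(3-methylbut-2-enyl)phenol (racemic) | CC(O)c1c(O)cc(OC)c(CC=C(C)C)c1O[Si](C)(C)C(C)(C)C
F2 | step 8 | {1-[2-(tert-butyldimethylsilyloxy)-6-hydroxy-4-methoxy-3-(3-methylbut-2-enyl)phenyl]ethyl}triphenylphosphonium bromide (racemic) | CC(c1c(O)cc(OC)c(CC=C(C)C)c1O[Si](C)(C)C(C)(C)C)[P+](c1ccccc1)(c1ccccc1)c1ccccc1.[Br-]
F0 | step 10 | none | none
F3 | step 2 | 1-[2-hydroxy-4-methoxy-6-(2-methylbut-3-yn-2-yloxy)phenyl]ethanone | CC(=O)c1c(O)cc(OC)cc1OC(C)(C)C#C
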